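Assumption (chemistry): oct-3-yn-2-one is taken as a purchasable ynone. The mono(bromomethylene) lactone 11 is drawn as its Z isomer, but either geometric isomer of 11 would lead to the same tetrabromide 12 and so to the same target.

Structural features

The target 13 is a single five-membered ring, a furan-2(5H)-one, with the lactone carbonyl at C2, an n-butyl chain on C3, bromine on C4 and an exocyclic dibromomethylene carbon C6 doubly bonded to C5. It has no stereocentre, and because C6 carries two identical bromines the exocyclic alkene has no geometric isomers; the problem is therefore one of regiochemistry and chemoselectivity only. The ring oxygen O1 is both the lactone oxygen and the enol oxygen of C5=C6, so the molecule is a cross-conjugated enol lactone with a fully substituted C3=C4 bond. The fragile points are the C4–Br bond (a vinylogous acyl bromide, open to nucleophilic addition–elimination and to insertion of zerovalent palladium), the enol lactone (hydrolysis) and the electron-poor exocyclic diene (oligomerisation in light or on storage). The real difficulty is to place one alkyl group and three vinylic bromines on a six-carbon skeleton with no doubt about which carbon carries what. The key step uses the fact that C2 is bonded only to C3, to O1 and to its own oxygen, so it can arrive as carbon monoxide 7 between a C3 vinyl iodide and the enol oxygen of a C5 methyl ketone; the acyclic iodoenone 6 then already holds C3, C4 with its bromine, C5 and C6. In 6 the E descriptor is the correct one for the isomer with iodine cis to acetyl, because bromine outranks the acetyl carbon at the alpha position; the structures are consistent as they stand.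

Logic of the disconnections

13 back to 11 and 9: one of the two C6–Br bonds is cut. Forward, 9 adds across C5=C6 of 11 to give 12, and loss of HBr restores the alkene with one more bromine. The gain is one halogen fewer on a substrate that is otherwise unchanged. The demand is that 9 adds to a deactivated bromovinyl enol ester while leaving the tetrasubstituted, electron-poor C3=C4 bond alone; 12 has a single hydrogen, on C6, so the elimination can only go one way.

11 back to 8 and 9: the remaining C6–Br bond is cut in the same manner through 10. This leaves a plain exocyclic methylene group, the form in which an enolised methyl ketone delivers C6. The demand is 1,2-addition to the enol-ester alkene without conjugate addition across the diene, and a base that removes a C6 hydrogen without attacking C4.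

8 back to 6 and 7: the C2–C3 and C2–O1 bonds are cut, which opens the only ring and removes the lactone carbonyl as 7. All substituents stay on an acyclic enone in which the C3/C4 pattern is already decided. The forward step must distinguish C–I from C–Br toward zerovalent palladium, and it needs iodine and acetyl on the same side of the alkene.

6 back to 1, 2, 3 and 4: the C4–I and C3–Br bonds are cut, which returns the alkyne. Forward, iodide from 2, carried by the silicon of 3, adds in conjugate fashion to give 5, and 4 brominates the central carbon of 5. The gain is a commercial eight-carbon ynone with all carbons of the precursor in place. The demand is net anti addition of the two halogens and the absence of free iodide once 4 is added.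

Other disconnections considered

Alternative 1: The cut is the lactone O1–C2 bond, with C2, C3, C4 and C5 taken together from a four-membered ring. Diisopropyl squarate A1 would receive, in two separate carbonyl additions, a butyl nucleophile and a dibromomethyl carbanion, giving 2-butyl-4-(dibromomethyl)-4-hydroxy-3-isopropoxycyclobut-2-en-1-one A2. On heating, A2 should open by a 4π electrocyclic reaction to a hydroxy vinylketene whose hydroxyl adds to the ketene carbon, giving 3-butyl-5-(dibromomethyl)-4-isopropoxyfuran-2(5H)-one A3.
- In its favour: the position of butyl at C3 follows from the order of the additions, and the ring closure is thermal, needing neither palladium nor carbon monoxide. No vinylic bromide is present when the ring forms, so the halide-selectivity question of the chosen plan does not arise; on these mechanistic points it is the better plan.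
- Against it here: A3 carries an isopropyl enol ether at C4, which must be cleaved and exchanged for bromide. C5 is saturated, so HBr must be removed across C5–C6 and a further bromination–elimination round is still needed to reach the dibromomethylene group. The alkoxide formed next to a CHBr2 group on the way to A2 could also close to a bromo epoxide.
- Comparison: on structure the two plans are equal, since neither has a stereocentre to control. On step economy this plan needs about eight steps against four.

Alternative 2: The cut is the C3–C4 bond, with the ester bond O1–C2 already present in an acyclic diester. Methyl 2-(hexanoyloxy)propanoate A4, an acylated lactic ester, would be treated with LiN(SiMe3)2. The enolate of the hexanoyl part attacks the methyl ester carbonyl in a Dieckmann condensation to give 3-butyl-4-hydroxy-5-methylfuran-2(5H)-one A5.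
- In its favour: commodity starting materials, no transition metal, no toxic gas, a robust ring closure, and a butyl position fixed by connectivity with no alkene geometry to secure. On cost, scale and certainty of the key step it is better than the chosen plan.
- Against it here: A5 has hydroxyl where bromine is needed at C4, and a saturated C5–CH3 unit. The hydroxyl must be exchanged for bromide, and C5 must be brominated under radical conditions and HBr eliminated merely to reach 8, where this plan would join the chosen route. That radical bromination has to tell C5–H from the allylic CH2 of the butyl chain.
- Comparison: the mechanism is simpler, but three oxidation-level corrections make it about seven steps against four.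

Alternative 3: The cut is C4–C5 and O1–C5. C2, C3 and C4 come from 3,3-dibromo-2-butylacrylic acid A6, and C5 and C6 from ethynyltrimethylsilane A7. Under Pd(PPh3)4 and CuI with an amine base, the bromide cis to the carboxyl group would undergo Sonogashira coupling, and the carboxylate would then add 5-exo-dig to the alkyne to give (Z)-4-bromo-3-butyl-5-[(trimethylsilyl)methylene]furan-2(5H)-one A8.
- In its favour: ring and exocyclic carbon are assembled in one operation without carbon monoxide, which is better for safe handling. The silyl group is an ipso handle, so bromodesilylation of A8 would lead straight to 11, where this plan joins the chosen route. It is the equal of the chosen plan in carrying the C4 bromide through a palladium step.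
- Against it here: telling apart two bromides on the same carbon is a finer selectivity than iodide against bromide. A 6-endo closure to a pyranone and a second coupling at C4 are competing paths. A6 itself needs about two steps (dibromo-olefination of an α-keto ester, then saponification).
- Comparison: about five steps against four, so nearly equal in step economy. The chosen plan is preferred because its precursor comes in one step from a commercial ynone and its halide selectivity rests on the larger I/Br difference.

Key step: step 2

Step 1
Reactants: 1 oct-3-yn-2-one; 2 sodium iodide; 3 chlorotrimethylsilane; 4 N-bromosuccinimide
Product: 6 (E)-3-bromo-4-iodooct-3-en-2-one, via silyl allenol ether 5 (not isolated)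
Conditions: NaI (1.0 equiv), Me3SiCl (1.0 equiv), MeCN–CH2Cl2, −40 °C; then NBS (1.05 equiv), −40 → 0 °C, dark; aqueous work-up
Reagents that add atoms: sodium iodide [Na+].[I-]; N-bromosuccinimide O=C1CCC(=O)N1Br
Why: Conjugate addition of iodide from Me3SiI (made in the flask from NaI and Me3SiCl) to an ynone is a known way to β-iodo silyl allenol ethers, and α-bromination of a silyl enol ether with NBS is standard. The enol-ether π bond of 5 lies in the plane of the C4 substituents, so bromine should enter at C3 on the side away from the large iodine, giving net anti addition of I and Br and hence the E isomer with iodine cis to acetyl. One equivalent of iodide and low temperature are used so that no iodide is left to be oxidised by NBS or to isomerise the product.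

Step 2
Reactants: 6 (E)-3-bromo-4-iodooct-3-en-2-one; 7 carbon monoxide
Product: 8 4-bromo-3-butyl-5-methylenefuran-2(5H)-one
Conditions: CO (1 atm, balloon), Pd(PPh3)2Cl2 (5 mol %), Et3N (2 equiv), dry MeCN, 25–40 °C, dark
Reagents that add atoms: carbon monoxide [C-]#[O+]
Why: Pd(PPh3)2Cl2 is reduced in the flask to zerovalent palladium, which should insert into the C–I bond of 6 (the weakest carbon–halogen bond and a vinylogous acyl iodide) to give a divalent vinylpalladium iodide; migratory insertion of CO then gives the acylpalladium. Et3N can enolise the acetyl group only toward its methyl carbon, and the enol(ate) oxygen attacks the acyl carbon, releasing zerovalent palladium and forming C2–C3 and C2–O1 in one catalytic cycle. The closest known reaction type is the palladium-catalysed carbonylative lactonisation of (Z)-β-iodoenones to γ-ylidenebutenolides, in which iodine is cis to the acyl group exactly as in E-configured 6. The ring closes by a 5-exo-trig acyl substitution through oxygen; attack through the enolate carbon would be a 5-(enolendo)-exo-trig closure, which the ring-closure rules for enolates disfavour. No stereocentre is formed and the new exocyclic alkene is a methylene group, so no geometry has to be controlled. The step needs selectivity for C–I over both kinds of C–Br bond; this rests on the much faster oxidative addition of vinyl iodides at 25–40 °C with PPh3 ligands and on stopping at full conversion of 6, because the C4–Br bond of 8 is itself activated. It also needs iodine cis to acetyl, which the anti dihalogenation of step 1 provides and which is preserved by working in the dark and using 6 soon after it is made.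

Step 3
Reactants: 8 4-bromo-3-butyl-5-methylenefuran-2(5H)-one; 9 bromine
Product: 11 (Z)-4-bromo-5-(bromomethylene)-3-butylfuran-2(5H)-one, via lactone dibromide 10 (not isolated)
Conditions: Br2 (1.0 equiv), CH2Cl2, 0 °C, dark, until the colour fades; then Et3N (1.2 equiv), 0 °C
Reagents that add atoms: bromine BrBr
Why: Electrophilic addition of Br2 should occur at the enol-ester alkene C5=C6, which is far more nucleophilic than the tetrasubstituted, acceptor-substituted C3=C4 bond, giving racemic 10. Only C6 carries β-hydrogens, so amine-induced E2 loss of HBr with the ionisable C5 bromide as leaving group restores the exocyclic alkene. The Z isomer (bromine on the O1 side, away from the C4 bromine) should prevail, and the C5 stereocentre of 10 is destroyed.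

Step 4
Reactants: 11 (Z)-4-bromo-5-(bromomethylene)-3-butylfuran-2(5H)-one; 9 bromine
Product: 13 4-bromo-3-butyl-5-(dibromomethylene)furan-2(5H)-one, via lactone tetrabromide 12 (not isolated)
Conditions: Br2 (2 equiv), CH2Cl2, 25 °C, dark; evaporate excess Br2; then Et3N (1.2 equiv), CH2Cl2, 0 °C
Reagents that add atoms: bromine BrBr
Why: This is the same bromine addition–dehydrobromination, now on a bromovinyl enol ester that reacts more slowly, hence the excess of Br2 and the longer time. Racemic 12 has a single hydrogen, on C6, so E2 loss of HBr with the C5 bromide can only give the dibromomethylene group, which has no geometric isomers.

Compound list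
1 | oct-3-yn-2-one | CCCCC#CC(C)=O | starting material
2 | sodium iodide | [Na+].[I-] | starting material
3 | chlorotrimethylsilane | C[Si](C)(C)Cl | starting material
4 | N-bromosuccinimide | O=C1CCC(=O)N1Br | starting material
5 | trimethyl[(4-iodoocta-2,3-dien-2-yl)oxy]silane (racemic allene; silyl allenol ether) | CCCCC(I)=C=C(C)O[Si](C)(C)C | intermediate
6 | (E)-3-bromo-4-iodooct-3-en-2-one (iodine cis to acetyl) | CCCC/C(I)=C(\Br)C(C)=O | intermediate
7 | carbon monoxide | [C-]#[O+] | starting material
8 | 4-bromo-3-butyl-5-methylenefuran-2(5H)-one | CCCCC1=C(Br)C(=C)OC1=O | intermediate
9 | bromine | BrBr | starting material
10 | rac-4,5-dibromo-5-(bromomethyl)-3-butylfuran-2(5H)-one | CCCCC1=C(Br)C(Br)(CBr)OC1=O | intermediate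
11 | (Z)-4-bromo-5-(bromomethylene)-3-butylfuran-2(5H)-one | CCCCC1=C(Br)/C(=C/Br)OC1=O | intermediate
12 | rac-4,5-dibromo-3-butyl-5-(dibromomethyl)furan-2(5H)-one | CCCCC1=C(Br)C(Br)(C(Br)Br)OC1=O | intermediate
13 | 4-bromo-3-butyl-5-(dibromomethylene)furan-2(5H)-one | CCCCC1=C(Br)C(=C(Br)Br)OC1=O | target

Total step count: 4. Longest linear sequence: 4 steps (1 → 6 → 8 → 11 → 13).

Least certain steps

Step 2 (key step). The most likely failure is loss of chemoselectivity among the carbon–halogen bonds: once 6 is consumed, zerovalent palladium may insert into the activated C4–Br bond of 8. Enolisation of the acetyl group may also lag behind CO insertion, so that the acylpalladium decomposes before the oxygen can capture it. Geometric isomerisation of 6 before oxidative addition would stall the closure as well. Fallback, setting out from 6 and returning at 8: palladium-catalysed hydroxycarbonylation of 6 (CO, Pd(PPh3)2Cl2, Et3N, aqueous THF, 25 °C) traps the acylpalladium with water, a much faster nucleophile than a ketone enol, so the catalyst sees the bromides for a shorter time and at lower temperature. On acidification the resulting (Z)-keto acid should close to its ring tautomer 4-bromo-3-butyl-5-hydroxy-5-methylfuran-2(5H)-one F1. Dehydration of this lactol with P2O5 in CH2Cl2, the classical way to 5-ylidene butenolides, then gives 8. The O1–C2 bond is thus formed by addition of a carboxylic acid to the ketone, not by enol acylation.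

Step 1. The likely failures are erosion of the anti relationship of the two halogens (bromine delivered on the iodine side of 5), halogen scrambling through oxidation of residual iodide by 4, and protonation of 5 by adventitious HI before bromination. Each would lower the amount of the isomer that can lactonise. Fallback, setting out from 1 and returning at 6: anti addition of bromine 9 to the ynone (CH2Cl2, 0 °C) should give (E)-3,4-dibromooct-3-en-2-one F2. The β-bromide of F2 sits at the vinylogous acyl position and can be exchanged for iodide by addition–elimination with NaI and a catalytic amount of Me3SiCl in MeCN; the α-bromide, which is not at an electrophilic carbon, stays. The exchange is under thermodynamic control and is expected to favour the isomer that avoids a cis I/Br pair, which is 6.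

Step 3. The likely failures are oligomerisation of the cross-conjugated methylene lactone 8 before or during bromination, conjugate addition of bromine across C6=C5–C4=C3, and attack of the amine at C4 with displacement of bromide. Fallback, setting out from 8 and returning at 11: bromohydrin formation with NBS in aqueous acetone at 0 °C places bromine on C6 and water on the oxocarbenium carbon C5, giving 4-bromo-5-(bromomethyl)-3-butyl-5-hydroxyfuran-2(5H)-one F3. Dehydration of F3 with P2O5 in CH2Cl2 gives 11 without any amine base.

Step 4. The likely failures are sluggish, incomplete addition of bromine to the deactivated bromovinyl enol ester, radical bromination at the allylic CH2 of the butyl chain if the reaction is forced, and amine attack at C4 during the elimination. Fallback, setting out from 11 and returning at 13: NBS in aqueous acetone, a polar medium that speeds the ionic addition, should give the lactol 4-bromo-3-butyl-5-(dibromomethyl)-5-hydroxyfuran-2(5H)-one F4. Acid-promoted dehydration of F4 (P2O5, CH2Cl2, reflux) gives 13, again without amine.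

Further compounds
F1 | step 2 | 4-bromo-3-butyl-5-hydroxy-5-methylfuran-2(5H)-one (racemic) | CCCCC1=C(Br)C(C)(O)OC1=O
F2 | step 1 | (E)-3,4-dibromooct-3-en-2-one | CCCC/C(Br)=C(\Br)C(C)=O
F3 | step 3 | 4-bromo-5-(bromomethyl)-3-butyl-5-hydroxyfuran-2(5H)-one (racemic) | CCCCC1=C(Br)C(O)(CBr)OC1=O
F4 | step 4 | 4-bromo-3-butyl-5-(dibromomethyl)-5-hydroxyfuran-2(5H)-one (racemic) | CCCCC1=C(Br)C(O)(C(Br)Br)OC1=O
A1 | alternative 1 | diisopropyl squarate | CC(C)OC1=C(OC(C)C)C(=O)C1=O
A2 | alternative 1 | 2-butyl-4-(dibromomethyl)-4-hydroxy-3-isopropoxycyclobut-2-en-1-one (racemic) | CCCCC1=C(OC(C)C)C(O)(C(Br)Br)C1=O
A3 | alternative 1 | 3-butyl-5-(dibromomethyl)-4-isopropoxyfuran-2(5H)-one (racemic) | CCCCC1=C(OC(C)C)C(C(Br)Br)OC1=O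
A4 | alternative 2 | methyl 2-(hexanoyloxy)propanoate | CCCCCC(=O)OC(C)C(=O)OC
A5 | alternative 2 | 3-butyl-4-hydroxy-5-methylfuran-2(5H)-one | CCCCC1=C(O)C(C)OC1=O
A6 | alternative 3 | 3,3-dibromo-2-butylacrylic acid | CCCCC(C(=O)O)=C(Br)Br
A7 | alternative 3 | ethynyltrimethylsilane | C#C[Si](C)(C)C
A8 | alternative 3 | (Z)-4-bromo-3-butyl-5-[(trimethylsilyl)methylene]furan-2(5H)-one | CCCCC1=C(Br)/C(=C/[Si](C)(C)C)OC1=O
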